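Prostaglandin numbering (C1–C20) is used for atoms throughout; compound numbers are those of the steps.

## Structural features

The target is a C20 hydroxy acid built on one cyclopentane ring (C8–C12). C8 carries the saturated seven-carbon carboxyl chain (C1–C7) and C12 carries the eight-carbon chain with the E-configured C13=C14 olefin and the allylic 15S alcohol. Of the four ring stereocentres, C8/C9, C8/C12 and C11/C12 are adjacent pairs, and the C10 methylene separates C9 from C11. The two chains are trans, and the two hydroxyls are cis to each other and to the C8 chain. The fifth stereocentre, C15, lies three bonds outside the ring and cannot be steered from it. Fragile points are the allylic C15 alcohol (ionisation in acid), the β-hydroxy ketone and the cyclopentenone passed on the way (dehydration; base-induced shift of the olefin to C8=C12 through the doubly allylic C12–H), and the acyclic intermediates in which C8 is α to a carbonyl. The real difficulty is to relate four contiguous ring centres and the distant C15 centre without a rigid scaffold. The feature exploited is that C10 and C11 are the only neighbouring ring atoms that bear no carbon substituent. The C10–C11 bond can therefore be made last, as an olefin, by joining the CH2 termini of a vinyl group on the C9 carbonyl and a vinyl group on C12. C9 and C12 are 1,3-related through C8, not 1,4. The enone so formed then offers C11 for oxygenation and C9 for reduction.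

## Logic of the disconnections

**17 to 15.** No skeletal bond is cut; the O–Si bonds at O11 and O15 and the ester O–CH3 bond are broken last. This keeps the acid and both secondary alcohols masked through every organometallic and hydride step. Little simplicity is gained, but the choice of groups matters: both silyl ethers are the same and fall together, and the ester is cleaved in the same flask. The forward step must stay below the acidity at which the allylic C15 alcohol ionises.

**15 to 14.** The C9–H bond is cut, taking the C9 carbinol back to a ketone. One stereocentre disappears and the ring becomes a β-silyloxy ketone. The forward reduction must deliver hydride from the face opposite the adjacent C8 chain and the O11 silyl group.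

**14 to 11 (through 13 and 12).** The C11–O bond is cut by way of a C10–C11 epoxide. An enone accepts oxygen at its β carbon, so C11 need not be carried as a stereocentre earlier. Two ring centres (C9, C11) are now gone and C10=C11 appears, which is the retron for metathesis. Forward, the hydroperoxide must attack anti to the C12 chain, and the C10–O bond must be cleaved reductively without β-elimination.

**11 to 10.** The C10=C11 ring bond is cut. It is the only ring bond whose two carbons are unsubstituted by carbon, so opening it leaves two vinyl groups and an acyclic chain. Only the adjacent pair C8/C12 and the remote C15 remain as stereocentres, and the ring is gone. The forward closure must choose the two terminal olefins over C13=C14 and must not disturb the enolisable C8 or the doubly allylic C12.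

**10 to 8 (through 9).** The C9–C10 bond is cut and C9 is returned to the aldehyde level. A vinyl ketone is too reactive to carry, whereas the aldehyde is the native product of enamine catalysis. The forward addition must prefer the aldehyde to the ester and must not enolise C8; the oxidation must be non-basic.

**8 to 6 and 7.** The C8–C12 bond is cut. It is the only bond joining the two remaining adjacent stereocentres, and it divides the molecule into an upper-chain half and a lower-chain half of similar size. Each centre can then be assigned to its own catalyst. The nucleophile must attack the internal carbon of an allyl unit that carries an alkenyl arm, and both catalysts must override the resident C15 centre.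

**6 to 2 and 3.** The C12–C13 bond is cut. An alkenyl metal made by syn hydrometalation of an alkyne fixes the E geometry, and the C12 carbinol configuration is irrelevant because this centre is ionised later. The forward step needs 1,2-addition to an enal and tolerance of the silyl ether.

**2 to 1.** Only the O15–Si bond is cut. C15 is bought as a single enantiomer, so the remote stereocentre costs no reaction.

## Other disconnections considered

**Alternative 1:** The ring is cut at C8–C9 and C11=C12 and the C9 oxygen is tied to C6 as a lactol. In the forward direction two molecules of succinaldehyde A2 would be joined by a proline-catalysed aldol and an amine-salt-catalysed aldol condensation to the bicyclic enal A1. The lower chain would then be added at C12 by organocopper conjugate addition. C11 would be oxygenated by ozonolysis of the trapped enol ether followed by reduction, and the upper chain attached at C6 by a Wittig reaction.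
- In its favour: a very cheap C4 feedstock, and C8, C9 and the cis ring fusion from one catalytic step.
- Better than the chosen plan: the 9α oxygen is present from the first step, so no late ketone reduction is needed.
- Equal: both plans rest on enamine catalysis and both bring C15 in from the same chiral alcohol.
- Against it here: the dimerisation must compete with oligomerisation of A2, so material throughput at the first step is inherently low. A C6 lactol and Wittig logic also delivers a C5=C6 olefin, which for this saturated target must be hydrogenated in the presence of C13=C14.
- Comparison: it builds the ring first and adds both chains stoichiometrically, whereas the chosen plan joins both chains catalytically and closes the ring afterwards. In step count it should be somewhat shorter, even with the extra hydrogenation.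

**Alternative 2:** Four bonds (C8–C12, C9–O, C11–O, C15–O) are cut at once. Forward, the cyclooxygenase would convert dihomo-γ-linolenic acid A4 with two molecules of O2 into the endoperoxide A3. Reduction of the O–O bond (SnCl2 or PPh3) would then give 17.
- Better than the chosen plan: step economy and stereocontrol. Two operations, no protecting groups, and all five stereocentres set by the enzyme.
- Against it: a bicyclic peroxide of this kind is expected to rearrange readily to hydroxy ketones, the enzyme is membrane-bound and self-inactivating, and A4 is itself a costly polyunsaturated acid. This makes it a biotransformation on a small scale, not a synthesis from simple building blocks.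
- Comparison: a radical cascade under enzyme control against stepwise polar and organometallic chemistry. The chosen plan is far longer but scalable, and open to variation of either chain.

**Alternative 3:** The bonds C12–C13 and C7–C8 are cut on a preformed ring. Forward, the lithium alkenyl(dimethyl)zincate made from the vinyl iodide A7 would add to C12 of the silyloxy enone A6, and the C8 enolate would be alkylated by the allylic iodide A8, giving A5. Saturation of C5=C6 would give 14 and join the chosen route at step 10.
- Better than the chosen plan: the C11 oxygen is in place from the start, so the epoxidation and reductive opening, with their facial-selectivity question, are avoided. C8 and C12 follow from C11 by substrate control.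
- Equal: the end of the route (steps 10 and 11).
- Better, if A6, A7 and A8 are bought: the longest linear sequence.
- Against it here: a saturated alkyl iodide cannot trap the enolate efficiently, so the upper chain must enter as an allylic unit and then be hydrogenated selectively beside C13=C14. A6 and A8 each cost several steps. The coupling needs stoichiometric organolithium and Me2Zn at low temperature, with β-elimination of the O11 silyl group from an equilibrated enolate as an inherent hazard.
- Comparison: stoichiometric conjugate addition and alkylation on a chiral ring against catalytic C–C bond formation followed by metathesis. Overall step counts are comparable once the building blocks are included.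

Key step: step 6

The ligand L, 5-(dinaphtho[2,1-d:1',2'-f][1,3,2]dioxaphosphepin-4-yl)-5H-dibenzo[b,f]azepine, is used in step 3 as the enantiomer that gives the required C12 configuration. That centre is set by the ligand alone.

## Route

Step 1
Reactants: 1 (S)-oct-1-yn-3-ol
Product: 2 (S)-tert-butyldimethyl(oct-1-yn-3-yloxy)silane
Conditions: TBSCl, imidazole, DMF, 0 °C to rt
Reagents that add atoms: tert-butyldimethylsilyl chloride, CC(C)(C)[Si](C)(C)Cl
Why: Standard silylation of a secondary propargylic alcohol; no bond to C15 is broken, so the S configuration is carried over unchanged.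

Step 2
Reactants: 2 (S)-tert-butyldimethyl(oct-1-yn-3-yloxy)silane; 3 acrolein
Product: 6 (3RS,4E,6S)-6-[(tert-butyldimethylsilyl)oxy]undeca-1,4-dien-3-ol, via alkenylzirconocene chloride 4 (not isolated), via alkenyl(methyl)zinc 5 (not isolated)
Conditions: Cp2Zr(H)Cl, CH2Cl2, rt; Me2Zn, −65 °C; 3, 0 °C; then H2O (pH 7 buffer)
Reagents that add atoms: none
Why: Syn hydrozirconation of the terminal alkyne places the metal at C13 and fixes the E geometry; zirconium-to-zinc transmetalation gives an alkenylzinc that adds 1,2 to the enal. The C12 carbinol forms as both epimers, which does not matter because C12 is ionised in step 3.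

Step 3
Reactants: 6 (3RS,4E,6S)-6-[(tert-butyldimethylsilyl)oxy]undeca-1,4-dien-3-ol; 7 methyl 9-oxononanoate
Product: 8 methyl (8R,9R,10E,12S)-12-[(tert-butyldimethylsilyl)oxy]-9-ethenyl-8-formylheptadec-10-enoate
Conditions: [Ir(cod)Cl]2 (3 mol %), ligand L (12 mol %, of the handedness that gives 8), (S)-2-{bis[3,5-bis(trifluoromethyl)phenyl](trimethylsilyloxy)methyl}pyrrolidine (15 mol %), (MeO)2P(O)OH (0.5 equiv), 7 (2 equiv), ClCH2CH2Cl, 25 °C
Reagents that add atoms: none
Why: Dual iridium/amine catalysis (allylic substitution combined with enamine α-alkylation of a linear aldehyde): acid-assisted ionisation of either C12 epimer of 6 gives one allyl complex of trivalent iridium spanning C10–C12, and the enamine of 7 attacks its alkenyl-substituted terminus C12, as is usual for iridium. The ligand fixes the face of C12 and the S-configured amine shields one enamine face, giving 8R by the same sense as in its other α-functionalisations, so the two adjacent centres are set independently; the E olefin is a spectator.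

Step 4
Reactants: 8 methyl (8R,9R,10E,12S)-12-[(tert-butyldimethylsilyl)oxy]-9-ethenyl-8-formylheptadec-10-enoate
Product: 9 methyl (8R,9R,10E,12S)-12-[(tert-butyldimethylsilyl)oxy]-9-ethenyl-8-(1-hydroxyprop-2-en-1-yl)heptadec-10-enoate (both epimers at the new carbinol carbon)
Conditions: CH2=CHMgBr (1.3 equiv), THF, −78 °C; then H2O (pH 7 buffer)
Reagents that add atoms: vinylmagnesium bromide, C=C[Mg]Br
Why: Grignard 1,2-addition; at −78 °C the aldehyde reacts far faster than the methyl ester and enolisation of the α-branched aldehyde is slow, so C8 is kept. The new carbinol centre is erased in step 5.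

Step 5
Reactants: 9 methyl (8R,9R,10E,12S)-12-[(tert-butyldimethylsilyl)oxy]-9-ethenyl-8-(1-hydroxyprop-2-en-1-yl)heptadec-10-enoate
Product: 10 methyl (8R,9R,10E,12S)-12-[(tert-butyldimethylsilyl)oxy]-9-ethenyl-8-(prop-2-enoyl)heptadec-10-enoate
Conditions: Dess–Martin periodinane, NaHCO3, CH2Cl2, 0 °C to rt; used at once
Reagents that add atoms: none
Why: Dess–Martin oxidation of the allylic alcohol under buffered, non-basic conditions gives the vinyl ketone without enolising C8 or moving the skipped diene into conjugation. The sensitive dienone is not stored.

Step 6
Reactants: 10 methyl (8R,9R,10E,12S)-12-[(tert-butyldimethylsilyl)oxy]-9-ethenyl-8-(prop-2-enoyl)heptadec-10-enoate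
Product: 11 prostaglandin A1 methyl ester 15-tert-butyldimethylsilyl ether
Conditions: second-generation Grubbs catalyst (H2IMes)(PCy3)Cl2Ru=CHPh (5 mol %), CH2Cl2 (0.005 M), 40 °C
Reagents that add atoms: none
Why: Ring-closing olefin metathesis by the metallacyclobutane mechanism: the benzylidene exchanges with the least hindered and most electron-rich olefin, the C12 vinyl group, to give a ruthenium alkylidene at C11; this adds across the C10 terminus of the vinyl ketone in a [2+2] step, and cycloreversion forms C10=C11 and a ruthenium methylidene that leaves as ethylene in the next turnover. The closest known reaction type is the closure of vinyl ketones onto terminal olefins to give cyclopent-2-enones with N-heterocyclic-carbene ruthenium catalysts. The ring closed is the five-membered carbocycle C8–C9–C10–C11–C12, made by joining two vinyl termini whose anchoring carbons C9 and C12 are 1,3-related through C8, so closure is entropically easy and the new olefin is necessarily cis. No stereocentre is created, and C8 and C12 are untouched because the medium is neutral and aprotic. The selectivity needed is among three olefins: an alkylidene at C11 cannot close onto C13=C14 (that would be a three-membered ring), so loss of the lower chain could only begin from an alkylidene at C10 or at C13/C14. Both are disfavoured, the first because acyl-substituted alkylidenes form slowly, the second because C13=C14 is 1,2-disubstituted and flanked by the branched C12 and the silyloxy-bearing C15. High dilution suppresses cross-metathesis between C12 vinyl groups, and a short reaction time limits ruthenium hydride formation, which could move the C10–C14 skipped diene into conjugation.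

Step 7
Reactants: 11 prostaglandin A1 methyl ester 15-tert-butyldimethylsilyl ether
Product: 12 10α,11α-epoxy-10,11-dihydroprostaglandin A1 methyl ester 15-tert-butyldimethylsilyl ether
Conditions: 30% aq. H2O2, NaOH (substoichiometric), MeOH, −40 °C
Reagents that add atoms: hydrogen peroxide, OO
Why: Weitz–Scheffer nucleophilic epoxidation: the hydroperoxide anion adds to C11 from the face opposite the adjacent C12 chain and the enolate closes the oxirane on the same face, setting C10 and C11. The low temperature limits base-induced migration of the enone olefin and ester hydrolysis.

Step 8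
Reactants: 12 10α,11α-epoxy-10,11-dihydroprostaglandin A1 methyl ester 15-tert-butyldimethylsilyl ether
Product: 13 prostaglandin E1 methyl ester 15-tert-butyldimethylsilyl ether
Conditions: SmI2 (2.5 equiv), THF/MeOH, −90 °C
Reagents that add atoms: none
Why: Two-electron reductive cleavage of an α,β-epoxy ketone by samarium diiodide breaks only the C10–O bond α to the carbonyl, so the C11–O bond and its configuration are retained. Methanol protonates the samarium enolate at low temperature before β-elimination can occur; ester and olefin are inert.

Step 9
Reactants: 13 prostaglandin E1 methyl ester 15-tert-butyldimethylsilyl ether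
Product: 14 prostaglandin E1 methyl ester 11,15-bis(tert-butyldimethylsilyl) ether
Conditions: TBSCl, imidazole, DMF, rt
Reagents that add atoms: tert-butyldimethylsilyl chloride, CC(C)(C)[Si](C)(C)Cl
Why: Silylation of the secondary C11 alcohol; imidazole is too weak a base to trigger β-elimination of the β-oxy ketone at room temperature. The bulky α-oriented silyl ether is wanted to steer step 10.

Step 10
Reactants: 14 prostaglandin E1 methyl ester 11,15-bis(tert-butyldimethylsilyl) ether
Product: 15 prostaglandin F1alpha methyl ester 11,15-bis(tert-butyldimethylsilyl) ether
Conditions: LiBH(s-Bu)3 (1.3 equiv), THF, −78 °C; then H2O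
Reagents that add atoms: none
Why: Ketone reduction by a bulky trialkylborohydride: hydride reaches C9 from the face away from the adjacent C8 chain and the O11 silyl group, giving the 9α (9S) alcohol. The ester is inert at −78 °C.

Step 11
Reactants: 15 prostaglandin F1alpha methyl ester 11,15-bis(tert-butyldimethylsilyl) ether
Product: 17 prostaglandin F1alpha, via prostaglandin F1alpha methyl ester 16 (not isolated)
Conditions: 1.5% aq. HCl/THF (2:3), rt; then LiOH·H2O (excess), rt; then aq. HCl to pH 4
Reagents that add atoms: lithium hydroxide, [Li+].[OH-]
Why: Acid-catalysed hydrolysis of both silyl ethers followed by saponification of the methyl ester in the same flask. No stereocentre is involved, and dilute acid at room temperature stays below the point at which the allylic C15 alcohol ionises.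

## Compound list

1 | (S)-oct-1-yn-3-ol | CCCCC[C@H](O)C#C | starting material
2 | (S)-tert-butyldimethyl(oct-1-yn-3-yloxy)silane | CCCCC[C@H](O[Si](C)(C)C(C)(C)C)C#C | intermediate
3 | acrolein | C=CC=O | starting material
4 | chloro{(1E,3S)-3-[(tert-butyldimethylsilyl)oxy]oct-1-en-1-yl}bis(cyclopentadienyl)zirconium | CCCCC[C@H](O[Si](C)(C)C(C)(C)C)/C=C/[Zr](Cl)(C1C=CC=C1)C1C=CC=C1 | intermediate (not isolated)
5 | {(1E,3S)-3-[(tert-butyldimethylsilyl)oxy]oct-1-en-1-yl}(methyl)zinc | CCCCC[C@H](O[Si](C)(C)C(C)(C)C)/C=C/[Zn]C | intermediate (not isolated)
6 | (3RS,4E,6S)-6-[(tert-butyldimethylsilyl)oxy]undeca-1,4-dien-3-ol | CCCCC[C@H](O[Si](C)(C)C(C)(C)C)/C=C/C(O)C=C | intermediate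
7 | methyl 9-oxononanoate | COC(=O)CCCCCCCC=O | starting material
8 | methyl (8R,9R,10E,12S)-12-[(tert-butyldimethylsilyl)oxy]-9-ethenyl-8-formylheptadec-10-enoate | CCCCC[C@H](O[Si](C)(C)C(C)(C)C)/C=C/[C@H]([C@@H](CCCCCCC(=O)OC)C=O)C=C | intermediate
9 | methyl (8R,9R,10E,12S)-12-[(tert-butyldimethylsilyl)oxy]-9-ethenyl-8-(1-hydroxyprop-2-en-1-yl)heptadec-10-enoate, both carbinol epimers | CCCCC[C@H](O[Si](C)(C)C(C)(C)C)/C=C/[C@H]([C@@H](CCCCCCC(=O)OC)C(O)C=C)C=C | intermediate
10 | methyl (8R,9R,10E,12S)-12-[(tert-butyldimethylsilyl)oxy]-9-ethenyl-8-(prop-2-enoyl)heptadec-10-enoate | CCCCC[C@H](O[Si](C)(C)C(C)(C)C)/C=C/[C@H]([C@@H](CCCCCCC(=O)OC)C(=O)C=C)C=C | intermediate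
11 | prostaglandin A1 methyl ester 15-tert-butyldimethylsilyl ether; methyl 7-[(1R,2S)-2-{(1E,3S)-3-[(tert-butyldimethylsilyl)oxy]oct-1-en-1-yl}-5-oxocyclopent-3-en-1-yl]heptanoate | CCCCC[C@H](O[Si](C)(C)C(C)(C)C)/C=C/[C@@H]1[C@@H](CCCCCCC(=O)OC)C(=O)C=C1 | intermediate
12 | 10α,11α-epoxy-10,11-dihydroprostaglandin A1 methyl ester 15-tert-butyldimethylsilyl ether | CCCCC[C@H](O[Si](C)(C)C(C)(C)C)/C=C/[C@@H]1[C@@H](CCCCCCC(=O)OC)C(=O)[C@H]2O[C@@H]12 | intermediate
13 | prostaglandin E1 methyl ester 15-tert-butyldimethylsilyl ether | CCCCC[C@H](O[Si](C)(C)C(C)(C)C)/C=C/[C@@H]1[C@@H](CCCCCCC(=O)OC)C(=O)C[C@H]1O | intermediate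
14 | prostaglandin E1 methyl ester 11,15-bis(tert-butyldimethylsilyl) ether | CCCCC[C@H](O[Si](C)(C)C(C)(C)C)/C=C/[C@@H]1[C@@H](CCCCCCC(=O)OC)C(=O)C[C@H]1O[Si](C)(C)C(C)(C)C | intermediate
15 | prostaglandin F1alpha methyl ester 11,15-bis(tert-butyldimethylsilyl) ether | CCCCC[C@H](O[Si](C)(C)C(C)(C)C)/C=C/[C@@H]1[C@@H](CCCCCCC(=O)OC)[C@@H](O)C[C@H]1O[Si](C)(C)C(C)(C)C | intermediate
16 | prostaglandin F1alpha methyl ester | CCCCC[C@H](O)/C=C/[C@@H]1[C@@H](CCCCCCC(=O)OC)[C@@H](O)C[C@H]1O | intermediate (not isolated)
17 | prostaglandin F1alpha; 7-[(1R,2R,3R,5S)-3,5-dihydroxy-2-{(1E,3S)-3-hydroxyoct-1-en-1-yl}cyclopentyl]heptanoic acid | CCCCC[C@H](O)/C=C/[C@@H]1[C@@H](CCCCCCC(=O)O)[C@@H](O)C[C@H]1O | target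

## Step count and least certain steps

Total step count: 11. Longest linear sequence: 11 steps (1 to 17); 3 and 7 are bought and enter in steps 2 and 3.

**Step 6 (key step).** The most likely failure is slow closure onto the electron-poor vinyl ketone. Catalyst decay to ruthenium hydrides, with isomerisation at the doubly allylic C12, or intermolecular metathesis of the C12 vinyl group could then overtake ring closure. The fallback closes the ring one oxidation level lower. It sets out from 9: metathesis of 9 with the same catalyst (CH2Cl2, rt) joins two electronically unbiased terminal olefins and should give the 9-hydroxy cyclopentene F1 as a pair of carbinol epimers. Oxidation of this allylic alcohol with MnO2 comes back to the route at 11, and step 5 is not needed.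

**Step 3.** The most likely failure is incomplete control of C8. The catalyst pair may be mismatched with the resident C15 centre, or the α-branched aldehyde may epimerise through renewed enamine formation under the acid promoter. A minor share of attack at the allyl terminus C10 would be removed by chromatography. The fallback gives up kinetic control of C8 and sets it thermodynamically on the ring. It sets out from 6 and 7: the allylation is run with the iridium catalyst and an achiral amine (pyrrolidine), so that only C12 is controlled and 8 forms together with its C8 epimer F2. The mixture is taken through steps 4 to 6, which give the epimeric allylic alcohols F3, the epimeric dienone F4 and the cis-disubstituted cyclopentenone F5 beside 9, 10 and 11. Brief treatment with catalytic DBU in CH2Cl2 at 0 °C should epimerise C8 through the cross-conjugated dienolate towards the more stable trans arrangement, as is usual for 4,5-disubstituted cyclopent-2-enones, and so comes back to the route at 11. The exposure to base must be short, because deprotonation at C12 leads irreversibly to the C8=C12 enone.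

**Step 7.** The most likely failure is poor facial selectivity. The hydroperoxide anion is small and only the C12 chain differentiates the two faces, and the base may also start migration of the enone olefin. The fallback brings the C11 oxygen in through boron. It sets out from 11: copper-catalysed conjugate borylation (CuCl, NaOt-Bu, DPEphos, B2pin2, MeOH, THF, rt) should deliver the bulky boryl–copper species to C11 anti to the C12 chain and give the 11α-boryl ketone F6. Oxidation with NaBO3·4H2O in THF/H2O proceeds with retention at carbon and comes back to the route at 13; steps 7 and 8 are replaced.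

**Step 4.** The most likely failure is enolisation of the α-branched aldehyde by the basic Grignard reagent, with erosion of C8, together with partial attack on the methyl ester. The fallback makes the vinyl ketone without a basic carbon nucleophile. It sets out from 8: Pinnick oxidation (NaClO2, NaH2PO4, 2-methylbut-2-ene, t-BuOH/H2O) gives the carboxylic acid F7. 1-Chloro-N,N,2-trimethylprop-1-en-1-amine converts it under neutral conditions into the acid chloride F8. Stille acylation with tributyl(vinyl)stannane under zerovalent palladium catalysis, Pd(PPh3)4, then comes back to the route at 10; steps 4 and 5 are replaced.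

## Further compounds

F1 | step 6 | methyl (9RS,13E,15S)-15-[(tert-butyldimethylsilyl)oxy]-9-hydroxyprosta-10,13-dien-1-oate | CCCCC[C@H](O[Si](C)(C)C(C)(C)C)/C=C/[C@@H]1[C@@H](CCCCCCC(=O)OC)C(O)C=C1
F2 | step 3 | methyl (8S,9R,10E,12S)-12-[(tert-butyldimethylsilyl)oxy]-9-ethenyl-8-formylheptadec-10-enoate | CCCCC[C@H](O[Si](C)(C)C(C)(C)C)/C=C/[C@H]([C@H](CCCCCCC(=O)OC)C=O)C=C
F3 | step 3 | methyl (8S,9R,10E,12S)-12-[(tert-butyldimethylsilyl)oxy]-9-ethenyl-8-(1-hydroxyprop-2-en-1-yl)heptadec-10-enoate | CCCCC[C@H](O[Si](C)(C)C(C)(C)C)/C=C/[C@H]([C@H](CCCCCCC(=O)OC)C(O)C=C)C=C
F4 | step 3 | methyl (8S,9R,10E,12S)-12-[(tert-butyldimethylsilyl)oxy]-9-ethenyl-8-(prop-2-enoyl)heptadec-10-enoate | CCCCC[C@H](O[Si](C)(C)C(C)(C)C)/C=C/[C@H]([C@H](CCCCCCC(=O)OC)C(=O)C=C)C=C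
F5 | step 3 | methyl 7-[(1S,2S)-2-{(1E,3S)-3-[(tert-butyldimethylsilyl)oxy]oct-1-en-1-yl}-5-oxocyclopent-3-en-1-yl]heptanoate | CCCCC[C@H](O[Si](C)(C)C(C)(C)C)/C=C/[C@@H]1[C@H](CCCCCCC(=O)OC)C(=O)C=C1
F6 | step 7 | 11-deoxy-11α-(4,4,5,5-tetramethyl-1,3,2-dioxaborolan-2-yl)prostaglandin E1 methyl ester 15-tert-butyldimethylsilyl ether | CCCCC[C@H](O[Si](C)(C)C(C)(C)C)/C=C/[C@@H]1[C@@H](CCCCCCC(=O)OC)C(=O)C[C@H]1B1OC(C)(C)C(C)(C)O1
F7 | step 4 | (2R,3R,4E,6S)-6-[(tert-butyldimethylsilyl)oxy]-3-ethenyl-2-(7-methoxy-7-oxoheptyl)undec-4-enoic acid | CCCCC[C@H](O[Si](C)(C)C(C)(C)C)/C=C/[C@H]([C@@H](CCCCCCC(=O)OC)C(=O)O)C=C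
F8 | step 4 | methyl (8R,9R,10E,12S)-12-[(tert-butyldimethylsilyl)oxy]-8-(chlorocarbonyl)-9-ethenylheptadec-10-enoate | CCCCC[C@H](O[Si](C)(C)C(C)(C)C)/C=C/[C@H]([C@@H](CCCCCCC(=O)OC)C(=O)Cl)C=C
A1 | alternative 1 | (3aR,6aS)-2-hydroxy-3,3a,6,6a-tetrahydro-2H-cyclopenta[b]furan-5-carbaldehyde | O=CC1=C[C@H]2CC(O)O[C@H]2C1
A2 | alternative 1 | succinaldehyde (butanedial) | O=CCCC=O
A3 | alternative 2 | prostaglandin H1 | CCCCC[C@H](O)/C=C/[C@@H]1[C@@H](CCCCCCC(=O)O)[C@@H]2C[C@H]1OO2
A4 | alternative 2 | dihomo-γ-linolenic acid, (8Z,11Z,14Z)-icosa-8,11,14-trienoic acid | CCCCC/C=C\C/C=C\C/C=C\CCCCCCC(=O)O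
A5 | alternative 3 | prostaglandin E2 methyl ester 11,15-bis(tert-butyldimethylsilyl) ether | CCCCC[C@H](O[Si](C)(C)C(C)(C)C)/C=C/[C@@H]1[C@@H](C/C=C\CCCC(=O)OC)C(=O)C[C@H]1O[Si](C)(C)C(C)(C)C
A6 | alternative 3 | (R)-4-[(tert-butyldimethylsilyl)oxy]cyclopent-2-en-1-one | O=C1C[C@@H](O[Si](C)(C)C(C)(C)C)C=C1
A7 | alternative 3 | (S,E)-tert-butyl[(1-iodooct-1-en-3-yl)oxy]dimethylsilane | CCCCC[C@H](O[Si](C)(C)C(C)(C)C)/C=C/I
A8 | alternative 3 | methyl (Z)-7-iodohept-5-enoate | COC(=O)CCC/C=C\CI
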